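- We have a small charge of 0.20 M substrate, held for 80 min. Substrate gives target, written P, and isomer of the product, written Q, and we carry one ratio, R = Q/P, because the share of target is 1/(1+R).

| setting | green | violet | flask |
|---|---|---|---|
| substrate | 0.28 M | 0.44 M | 0.20 M |
| remark | run made earlier | run made earlier |  |
| time |  |  | 80 min |

| run | time / min | target / % | isomer of the product / % |
|---|---|---|---|
| green | 12.0 | 31.0 | 13.8 |
| green | 25.0 | 20.7 | 22.5 |
| green | 40.0 | 13.2 | 24.1 |
| green | 50.0 | 10.5 | 23.3 |
| green | 60.0 | 9.0 | 21.8 |
| green | 80.0 | 6.5 | 17.8 |
| violet | 5.00 | 26.9 | 5.8 |
| violet | 15.0 | 29.3 | 17.1 |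
| violet | 30.0 | 17.8 | 23.8 |
| violet | 40.0 | 13.2 | 24.5 |
| violet | 60.0 | 8.8 | 21.5 |
| violet | 80.0 | 5.9 | 18.0 |

(standard deviation of a reading: 0.3 percentage points)



* share of target in target plus isomer of the product at 20 s
* share of target in target plus isomer of the product at 5.0 min
* share of target in target plus isomer of the product at 80 min
* which of target and isomer of the product there is more of at 80 min

- First the charge: at 40.0 min, R reads 1.83 in the green run and 1.86 in the violet run, so we use one R curve for both, and for this flask, although its charge lies lower.
- With the main step alone, substrate to target, Q stays at zero, so R is zero and the share is 100%.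
- Adding target to isomer of the product makes R climb from zero. It reads 0.216 at 5.00 min (violet) and 0.445 at 12.0 min (green), a slope of 0.0328 /min.
- Adding a direct step from substrate to isomer of the product lets R start above zero. Our line through those readings meets time zero at S = 0.0517, a reading that carries the scatter. S is the rate of Q divided by the rate of P at the start, so time drops out: it is a selectivity factor.
- Our reckoning then gives the ratio R at the early time, 0.0626, and so a share of 94.1%. At 5.0 min the violet reading gives 82.3%.
- Late in the runs we stop using the line and read R directly. At 80.0 min it is 2.74 (green) and 3.05 (violet), so isomer of the product leads, and the two shares average 25.7%.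
- The forecast, noting “Both runs overlay once expressed as percent of charge”, gives 90%, 82% and 25.7%, with isomer of the product ahead. It parts from our reckoning at 20 s.
- The flask gives 93.0%, 83.4% and 24.8%, with isomer of the product ahead.

    substrate ⇌ target (K = 1.80, k = 0.100 /min)
    substrate ⇌ isomer of the product (K = 3.00, k = 0.00680 /min)
    target → over-reaction product (k = 0.0580 /min)
    target ⇌ isomer of the product (k = 0.0360 /min)

- In this flask, R at 20 s comes to 0.0753 against our 0.0626, and in the neighbour charged with 0.080 M it comes to 0.0755. Early on, substrate fed target, which stood at 31.1% after 8.00 min, and target and isomer of the product stood level at 22.0% after 23.6 min. Between 40.0 min and 80 min, over-reaction product, which forms from target, rose from 51.4% to 71.7%, while isomer of the product fell from 24.5% to 18.1% and target fell from 13.2% to 5.98%.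

(The data are simulated for substances that don't exist.)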